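## Retrosynthetic overview

1. The target is released last from its (R)-configured benzyl acetal by neutral hydrogenolysis, so the labile lactol stereocentre is carried as a configurationally stable 3-benzyloxyphthalide.
2. Both lactone rings are cut at their carbonyl carbons: one Pd-catalysed double carbonylation of a dibromo diaryl ether aldehyde (CO, benzyl alcohol) closes the seven-membered depsidone lactone and the five-membered phthalide acetal together and sets the stereocentre.
3. The diaryl ether comes from an Ullmann coupling of a ring A bromophenol with a symmetrical 2,6-dibromobenzaldehyde (ring B), whose two bromines are equivalent until the coupling.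
4. Ring A comes from creosol (benzylation, bromination, metalation–hydroxylation); ring B from 2-methylresorcinol (dibromination, MOM protection, metalation–formylation).
5. Ring order: rings A and B are bought as arenes; the seven-membered and five-membered rings form in the same step.

Assumption 1: the lactol carbon (the only stereocentre) can epimerise by ring–chain tautomerism in acid, base or protic media, so it is released in the last step under neutral aprotic conditions and target 16 is assumed to be configurationally stable when kept that way.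
Assumption 2: the sense of induction of the chiral ligand in step 9 cannot be predicted; whichever Me-DuPhos enantiomer delivers the (R)-acetal is used.

## Route

Step 1
Reactants: 1 2-methoxy-4-methylphenol (creosol)
Product: 2 1-(benzyloxy)-2-methoxy-4-methylbenzene
Conditions: BnBr, K2CO3, DMF, 60 °C
Reagents that add atoms: benzyl bromide, BrCc1ccccc1
Why: Williamson O-benzylation of the phenoxide; the benzyl group stays on this oxygen until the last step.

Step 2
Reactants: 2 1-(benzyloxy)-2-methoxy-4-methylbenzene
Product: 3 1-(benzyloxy)-5-bromo-2-methoxy-4-methylbenzene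
Conditions: N-bromosuccinimide, MeCN, 0 °C to 20 °C, dark
Reagents that add atoms: N-bromosuccinimide, O=C1CCC(=O)N1Br
Why: Electrophilic aromatic bromination goes to the only position para to an alkoxy group (para to OMe, ortho to CH3), as with 4-methylveratrole.

Step 3
Reactants: 3 1-(benzyloxy)-5-bromo-2-methoxy-4-methylbenzene
Product: 6 2-(benzyloxy)-6-bromo-3-methoxy-5-methylphenol, via aryllithium 4 (not isolated), via arylboronate 5 (not isolated)
Conditions: LiN(iPr)2, B(OiPr)3 (in situ trap), THF, −78 °C; then H2O2, NaOH (aq), 0 °C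
Reagents that add atoms: hydrogen peroxide, OO
Why: Directed ortho-metalation removes the most acidic ring proton (flanked by Br and OBn), in situ borylation outruns benzyne formation, and boronate oxidation turns C–B into C–OH.

Step 4
Reactants: 7 2-methylbenzene-1,3-diol (2-methylresorcinol)
Product: 8 4,6-dibromo-2-methylbenzene-1,3-diol
Conditions: Br2 (2 equiv), CHCl3, 0 °C
Reagents that add atoms: bromine, BrBr
Why: Electrophilic aromatic bromination takes the two positions that are ortho to one OH and para to the other; the position meta to both stays free.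

Step 5
Reactants: 8 4,6-dibromo-2-methylbenzene-1,3-diol
Product: 9 1,5-dibromo-2,4-bis(methoxymethoxy)-3-methylbenzene
Conditions: MOMCl, K2CO3, acetone, reflux
Reagents that add atoms: chloromethyl methyl ether, COCCl
Why: O-alkylation of both acidic bromophenols gives MOM ethers that tolerate LiN(iPr)2 and the Ullmann step and are later removed by acid without touching the benzyl ether.

Step 6
Reactants: 9 1,5-dibromo-2,4-bis(methoxymethoxy)-3-methylbenzene
Product: 11 2,6-dibromo-3,5-bis(methoxymethoxy)-4-methylbenzaldehyde, via aryllithium 10 (not isolated)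
Conditions: LiN(iPr)2, THF, −78 °C; then DMF, −78 °C to 0 °C; H2O
Reagents that add atoms: N,N-dimethylformamide, CN(C)C=O
Why: Deprotonation of the only ring C–H, acidified by two flanking bromines (as in 1,3-dibromobenzene to 2,6-dibromobenzaldehyde), and formylation with DMF give a symmetrical aldehyde with two equivalent bromines.

Step 7
Reactants: 6 2-(benzyloxy)-6-bromo-3-methoxy-5-methylphenol; 11 2,6-dibromo-3,5-bis(methoxymethoxy)-4-methylbenzaldehyde (2 equiv)
Product: 12 2-[2-(benzyloxy)-6-bromo-3-methoxy-5-methylphenoxy]-6-bromo-3,5-bis(methoxymethoxy)-4-methylbenzaldehyde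
Conditions: CuI (copper monoiodide, 10 mol %), picolinic acid (20 mol %), K3PO4, DMSO, 90 °C
Reagents that add atoms: none
Why: Ullmann-type Cu-catalysed O-arylation at a bromide activated by the ortho-formyl group, while the bromide of 6 is deactivated by its ortho-phenoxide and the excess of 11 keeps the reaction at mono-substitution.

Step 8
Reactants: 12 2-[2-(benzyloxy)-6-bromo-3-methoxy-5-methylphenoxy]-6-bromo-3,5-bis(methoxymethoxy)-4-methylbenzaldehyde
Product: 13 2-[2-(benzyloxy)-6-bromo-3-methoxy-5-methylphenoxy]-6-bromo-3,5-dihydroxy-4-methylbenzaldehyde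
Conditions: HCl (0.5 M in MeOH), 45 °C; aqueous work-up
Reagents that add atoms: none
Why: Acid-catalysed acetal cleavage removes both MOM groups and leaves the benzyl ether, the methyl ether, the aryl bromides and the aldehyde untouched.

Step 9
Reactants: 13 2-[2-(benzyloxy)-6-bromo-3-methoxy-5-methylphenoxy]-6-bromo-3,5-dihydroxy-4-methylbenzaldehyde
Product: 15 (1R)-1,11-bis(benzyloxy)-4-hydroxy-10-methoxy-5,8-dimethyl-1H-isobenzofuro[4,5-b][1,4]benzodioxepine-3,7-dione, via bromophthalide acetal 14 (not isolated)
Conditions: CO (5 bar), BnOH (1.5 equiv), Pd(OAc)2 (10 mol %), Me-DuPhos (12 mol %, the enantiomer that delivers the (R)-acetal), Et3N, 4 Å molecular sieves, toluene (0.02 M), 90 °C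
Reagents that add atoms: carbon monoxide, [C-]#[O+]; benzyl alcohol, OCc1ccccc1
Why: Proposed new method: zerovalent palladium inserts into both aryl–Br bonds and CO gives two acylpalladium bromides; the ring A acyl is captured by the neighbouring ring B phenol (seven-membered lactone) and the ring B acyl by the OH of the benzyl hemiacetal formed reversibly at the ortho-formyl group (five-membered 3-benzyloxyphthalide); because the hemiacetal enantiomers interconvert through the aldehyde, C–O reductive elimination from the diastereomeric acyl(alkoxide)palladium chelates of the bisphospholane selects one of them (dynamic kinetic resolution) and fixes the (R) acetal carbon; the closest known reactions are the carbonylative cyclisation of 2-bromobenzaldehydes with alcohols to racemic 3-alkoxyphthalides and the intramolecular carbonylative lactonisation of aryl halides that carry a phenol.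

Step 10
Reactants: 15 (1R)-1,11-bis(benzyloxy)-4-hydroxy-10-methoxy-5,8-dimethyl-1H-isobenzofuro[4,5-b][1,4]benzodioxepine-3,7-dione
Product: 16 (1R)-1,4,11-trihydroxy-10-methoxy-5,8-dimethyl-1H-isobenzofuro[4,5-b][1,4]benzodioxepine-3,7-dione (target CNP0211607.1)
Conditions: H2 (1 atm), Pd/C (10 % palladium on carbon, neutral), EtOAc, 20 °C
Reagents that add atoms: none
Why: Hydrogenolysis cleaves only the two PhCH2–O bonds (as with anomeric O-benzyl glycosides giving lactols), so no bond to the acetal carbon is broken and the (R) configuration from step 9 is kept in a neutral aprotic medium.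

## Compound list

1 | 2-methoxy-4-methylphenol (creosol) | Cc1ccc(O)c(OC)c1 | starting material
2 | 1-(benzyloxy)-2-methoxy-4-methylbenzene | Cc1ccc(OCc2ccccc2)c(OC)c1 | intermediate
3 | 1-(benzyloxy)-5-bromo-2-methoxy-4-methylbenzene | Cc1cc(OC)c(OCc2ccccc2)cc1Br | intermediate
4 | [2-(benzyloxy)-6-bromo-3-methoxy-5-methylphenyl]lithium (not isolated) | [Li]c1c(Br)c(C)cc(OC)c1OCc1ccccc1 | intermediate
5 | diisopropyl [2-(benzyloxy)-6-bromo-3-methoxy-5-methylphenyl]boronate (not isolated) | CC(C)OB(OC(C)C)c1c(Br)c(C)cc(OC)c1OCc1ccccc1 | intermediate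
6 | 2-(benzyloxy)-6-bromo-3-methoxy-5-methylphenol | Cc1cc(OC)c(OCc2ccccc2)c(O)c1Br | intermediate
7 | 2-methylbenzene-1,3-diol (2-methylresorcinol) | Cc1c(O)cccc1O | starting material
8 | 4,6-dibromo-2-methylbenzene-1,3-diol | Cc1c(O)c(Br)cc(Br)c1O | intermediate
9 | 1,5-dibromo-2,4-bis(methoxymethoxy)-3-methylbenzene | Cc1c(OCOC)c(Br)cc(Br)c1OCOC | intermediate
10 | [2,6-dibromo-3,5-bis(methoxymethoxy)-4-methylphenyl]lithium (not isolated) | [Li]c1c(Br)c(OCOC)c(C)c(OCOC)c1Br | intermediate
11 | 2,6-dibromo-3,5-bis(methoxymethoxy)-4-methylbenzaldehyde | O=Cc1c(Br)c(OCOC)c(C)c(OCOC)c1Br | intermediate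
12 | 2-[2-(benzyloxy)-6-bromo-3-methoxy-5-methylphenoxy]-6-bromo-3,5-bis(methoxymethoxy)-4-methylbenzaldehyde | Cc1cc(OC)c(OCc2ccccc2)c(Oc2c(OCOC)c(C)c(OCOC)c(Br)c2C=O)c1Br | intermediate
13 | 2-[2-(benzyloxy)-6-bromo-3-methoxy-5-methylphenoxy]-6-bromo-3,5-dihydroxy-4-methylbenzaldehyde | Cc1cc(OC)c(OCc2ccccc2)c(Oc2c(O)c(C)c(O)c(Br)c2C=O)c1Br | intermediate
14 | (3R)-3-(benzyloxy)-4-[2-(benzyloxy)-6-bromo-3-methoxy-5-methylphenoxy]-5,7-dihydroxy-6-methyl-2-benzofuran-1(3H)-one (not isolated) | Cc1cc(OC)c(OCc2ccccc2)c(Oc3c(O)c(C)c(O)c4c3[C@H](OCc3ccccc3)OC4=O)c1Br | intermediate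
15 | (1R)-1,11-bis(benzyloxy)-4-hydroxy-10-methoxy-5,8-dimethyl-1H-isobenzofuro[4,5-b][1,4]benzodioxepine-3,7-dione (benzyl ether of the ring A phenol, benzyl acetal of the lactol) | COc1cc(C)c2c(c1OCc4ccccc4)Oc1c(c(C)c(O)c3c1[C@H](OCc5ccccc5)OC3=O)OC2=O | intermediate
16 | (1R)-1,4,11-trihydroxy-10-methoxy-5,8-dimethyl-1H-isobenzofuro[4,5-b][1,4]benzodioxepine-3,7-dione | COc1cc(C)c2c(c1O)Oc1c(c(C)c(O)c3c1[C@H](O)OC3=O)OC2=O | target

## Step count and risks

Total steps: 10. Longest linear sequence: 7 (steps 1–3 or 4–6, then 7–10).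

**Step 9 (most likely to fail).** The risks are interception of the ring A acylpalladium by benzyl alcohol, slow oxidative addition at two hindered, electron-rich bromides, and low enantioselectivity. The fallback sets out from 13 and moves stereocontrol from the catalyst to a covalently bound auxiliary. The double carbonylation is run with Pd(OAc)2 and achiral Xantphos (the most reliable ligand for aryl bromide carbonylation) with (S)-1-phenylethanol in place of benzyl alcohol. This gives two separable diastereomers: (1R)-11-(benzyloxy)-4-hydroxy-10-methoxy-5,8-dimethyl-1-[(1S)-1-phenylethoxy]-1H-isobenzofuro[4,5-b][1,4]benzodioxepine-3,7-dione F1 and its (1S)-acetal epimer F2. They are separated by chromatography or crystallisation, and F2 is re-equilibrated to the F1/F2 mixture with catalytic TsOH in toluene. Hydrogenolysis of F1 (H2, Pd/C, EtOAc) cleaves the phenylethyl and benzyl C–O bonds and comes back to the route at 16.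

**Step 7.** The product is a diaryl ether with four ortho substituents, and Ullmann couplings of this kind can stall. The fallback sets out from 9 and 6 and makes the ether before the formyl group is present. Mono bromine–lithium exchange of 9 (n-BuLi, 1 equiv, THF, −78 °C) and B(OiPr)3 give [5-bromo-2,4-bis(methoxymethoxy)-3-methylphenyl]boronic acid F3. Oxidative Chan–Lam coupling of F3 with 6 (Cu(OAc)2, pyridine, 4 Å molecular sieves, air, CH2Cl2, 20 °C) gives 2-(benzyloxy)-4-bromo-3-[5-bromo-2,4-bis(methoxymethoxy)-3-methylphenoxy]-1-methoxy-5-methylbenzene F4, which has one ortho substituent fewer at the coupling site. Deprotonation of F4 at the ring B C–H between Br and the aryloxy group (LiN(iPr)2, THF, −78 °C) and DMF then comes back to the route at 12.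

**Step 3.** The ortho-bromo aryllithium can lose LiBr to a benzyne, and the benzyl ether can be metalated. The fallback sets out from 1 and introduces the oxygen before the bromine. Ortho-formylation of 1 (MgCl2, Et3N, paraformaldehyde, MeCN, reflux) gives 2-hydroxy-3-methoxy-5-methylbenzaldehyde F5. Benzylation (BnBr, K2CO3, DMF) gives 2-(benzyloxy)-3-methoxy-5-methylbenzaldehyde F6. Baeyer–Villiger oxidation (mCPBA, CH2Cl2) gives 2-(benzyloxy)-3-methoxy-5-methylphenyl formate F7, and methanolysis (K2CO3, MeOH) gives 2-(benzyloxy)-3-methoxy-5-methylphenol F8. Amine-catalysed ortho-bromination of F8 (N-bromosuccinimide, iPr2NH catalytic, CH2Cl2, 0 °C) comes back to the route at 6.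

## Further compounds

F1 | step 9 | (1R)-11-(benzyloxy)-4-hydroxy-10-methoxy-5,8-dimethyl-1-[(1S)-1-phenylethoxy]-1H-isobenzofuro[4,5-b][1,4]benzodioxepine-3,7-dione | COc1cc(C)c2c(c1OCc4ccccc4)Oc1c(c(C)c(O)c3c1[C@H](O[C@@H](C)c5ccccc5)OC3=O)OC2=O
F2 | step 9 | (1S)-11-(benzyloxy)-4-hydroxy-10-methoxy-5,8-dimethyl-1-[(1S)-1-phenylethoxy]-1H-isobenzofuro[4,5-b][1,4]benzodioxepine-3,7-dione | COc1cc(C)c2c(c1OCc4ccccc4)Oc1c(c(C)c(O)c3c1[C@@H](O[C@@H](C)c5ccccc5)OC3=O)OC2=O
F3 | step 7 | [5-bromo-2,4-bis(methoxymethoxy)-3-methylphenyl]boronic acid | Cc1c(OCOC)c(Br)cc(B(O)O)c1OCOC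
F4 | step 7 | 2-(benzyloxy)-4-bromo-3-[5-bromo-2,4-bis(methoxymethoxy)-3-methylphenoxy]-1-methoxy-5-methylbenzene | Cc1cc(OC)c(OCc2ccccc2)c(Oc2cc(Br)c(OCOC)c(C)c2OCOC)c1Br
F5 | step 3 | 2-hydroxy-3-methoxy-5-methylbenzaldehyde | Cc1cc(C=O)c(O)c(OC)c1
F6 | step 3 | 2-(benzyloxy)-3-methoxy-5-methylbenzaldehyde | Cc1cc(C=O)c(OCc2ccccc2)c(OC)c1
F7 | step 3 | 2-(benzyloxy)-3-methoxy-5-methylphenyl formate | Cc1cc(OC=O)c(OCc2ccccc2)c(OC)c1
F8 | step 3 | 2-(benzyloxy)-3-methoxy-5-methylphenol | Cc1cc(O)c(OCc2ccccc2)c(OC)c1
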